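**Retrosynthetic overview**

1. Feature used: C1 is the ring-fusion methine of the cis-fused γ-lactone (ring O–C14–C1–C15–C16) and carries C2, which is bonded to C3 of the C3–C4 oxirane. With the oxirane taken back to an E-C3=C4 alkene, C2–C3 is an sp3–sp2 bond, and C1–H can come from hydroboration of a C1=C2 exocyclic methylene on the lactone.
2. Late disconnections: oxirane ⇒ E-C3=C4 alkene (reagent-controlled epoxidation); C13–OAc ⇒ C13–OPMB; C15=CH2 ⇒ lactone enolate plus iminium salt.
3. Key disconnection C2–C3: 14-membered carbocycle ⇒ β-methylene lactone carrying the E-C3 alkenyl iodide (9-BBN hydroboration, then B-alkyl Suzuki–Miyaura ring closure).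
4. That precursor ⇒ vinyl lactone + (E)-1-iodo-2-methylpenta-1,4-diene (C3–C6, cross-metathesis at C6=C7); lactone ⇒ C14 aldehyde + 2-metallated butenyl silyl ether (chelation-controlled C14–C1 bond, then oxidative lactonisation); aldehyde ⇒ primary iodide from (S)-linalool (C7–C11 with the C8 carbinol) + PMB-protected (2S,3S)-epoxybutanol (C12–C14).
5. Ring order: γ-lactone (step 13), then the 14-membered carbocycle (step 16), then the oxirane (step 21).

Key step: step 16

Remark on the chemistry: cembrane locants C1–C16 are used for all intermediates; C13–O is carried as a 4-methoxybenzyl (PMB) ether because it must chelate in step 11, and the tertiary C8 hydroxyl is left free from step 12 onwards.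

**Route**

Step 1
Reactants: 1 (S)-linalool
Product: 2 triethyl{[(3S)-3,7-dimethylocta-1,6-dien-3-yl]oxy}silane
Conditions: Et3SiOTf, 2,6-lutidine, CH2Cl2, −78 → 0 °C
Reagents that add atoms: triethylsilyl trifluoromethanesulfonate, CC[Si](CC)(CC)OS(=O)(=O)C(F)(F)F
Why: Silylation of a tertiary alcohol with a silyl triflate and a hindered pyridine base is routine and masks the only acidic proton ahead of the organolithium steps, C8 (S) being carried over unchanged from linalool.

Step 2
Reactants: 2 linalool triethylsilyl ether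
Product: 4 (4S)-4-methyl-4-(triethylsilyloxy)hex-5-en-1-ol, via aldehyde 3 (not isolated)
Conditions: O3, CH2Cl2/MeOH, pyridine (trace), Sudan Red 7B end-point, −78 °C; Me2S; then NaBH4, 0 °C
Reagents that add atoms: ozone, [O-][O+]=O
Why: Chemoselective ozonolysis, in which ozone cleaves the electron-rich trisubstituted alkene much faster than the vinyl group on the quaternary silyloxy carbon, followed by borohydride reduction of aldehyde 3 in the same flask, releases C11 as a primary alcohol.

Step 3
Reactants: 4 (4S)-4-methyl-4-(triethylsilyloxy)hex-5-en-1-ol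
Product: 5 (3S)-6-iodo-3-methyl-3-(triethylsilyloxy)hex-1-ene
Conditions: I2, PPh3, imidazole, CH2Cl2, 0 °C
Reagents that add atoms: iodine, II
Why: Appel-type iodination converts the primary alcohol into the primary iodide under near-neutral conditions that leave the tertiary silyl ether and the vinyl group untouched.

Step 4
Reactants: 6 (E)-but-2-en-1-ol
Product: 7 [(2S,3S)-3-methyloxiran-2-yl]methanol
Conditions: Ti(OiPr)4 (cat.), L-(+)-diisopropyl tartrate, t-BuOOH, 4 Å sieves, CH2Cl2, −20 °C
Reagents that add atoms: tert-butyl hydroperoxide, CC(C)(C)OO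
Why: Sharpless asymmetric epoxidation of an E allylic alcohol with L-(+)-tartrate delivers oxygen to the face that gives the (2S,3S)-epoxy alcohol, which fixes the future C13 (C2 of 7) and, after later inversion, C12 (C3 of 7).

Step 5
Reactants: 7 [(2S,3S)-3-methyloxiran-2-yl]methanol
Product: 8 (2S,3S)-2-[(4-methoxybenzyloxy)methyl]-3-methyloxirane
Conditions: NaH, 4-MeOC6H4CH2Cl, Bu4NI (cat.), THF/DMF, 0 °C
Reagents that add atoms: 4-methoxybenzyl chloride, COc1ccc(CCl)cc1
Why: Williamson etherification of the primary alkoxide with a benzylic chloride under iodide catalysis at 0 °C outpaces Payne rearrangement and leaves the epoxide intact.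

Step 6
Reactants: 5 (3S)-6-iodo-3-methyl-3-(triethylsilyloxy)hex-1-ene; 8 (2S,3S)-2-[(4-methoxybenzyloxy)methyl]-3-methyloxirane
Product: 11 (2R,3S,7S)-1-(4-methoxybenzyloxy)-3,7-dimethyl-7-(triethylsilyloxy)non-8-en-2-ol, via alkyllithium 9 (not isolated), via alkylmagnesium bromide 10 (not isolated)
Conditions: t-BuLi (2.1 equiv), Et2O/pentane, −78 °C; MgBr2·OEt2, −78 → −40 °C; CuI (10 mol %), 8, THF, −40 → 0 °C
Reagents that add atoms: none
Why: Iodine–lithium exchange at −78 °C gives primary alkyllithium 9 without radical 5-exo cyclisation onto the vinyl group, and after transmetalation the copper-catalysed Grignard opening of the epoxy ether occurs by SN2 attack at the methyl-bearing carbon remote from the deactivating CH2O substituent, with inversion there, so that C12 becomes S while C13 (R) keeps the epoxide configuration.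

Step 7
Reactants: 11 (2R,3S,7S)-1-(4-methoxybenzyloxy)-3,7-dimethyl-7-(triethylsilyloxy)non-8-en-2-ol
Product: 12 (4R)-2-(4-methoxyphenyl)-4-[(2S,6S)-6-methyl-6-(triethylsilyloxy)oct-7-en-2-yl]-1,3-dioxolane (acetal carbon as epimer mixture)
Conditions: DDQ, 4 Å sieves, CH2Cl2, 0 °C
Reagents that add atoms: none
Why: Oxidative acetalisation, in which anhydrous DDQ abstracts benzylic hydride from the PMB ether and the adjacent C13 hydroxyl traps the oxocarbenium ion as a five-membered 4-methoxybenzylidene acetal, whose new acetal centre forms as an inconsequential epimer mixture.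

Step 8
Reactants: 12 4-methoxybenzylidene acetal
Product: 13 (2R,3S,7S)-2-(4-methoxybenzyloxy)-3,7-dimethyl-7-(triethylsilyloxy)non-8-en-1-ol
Conditions: iBu2AlH, CH2Cl2, −78 → 0 °C; aq. potassium sodium tartrate
Reagents that add atoms: none
Why: Regioselective reductive acetal opening, in which the aluminium hydride coordinates the less hindered primary oxygen and delivers hydride to the acetal carbon, leaves the PMB group on the secondary C13 oxygen and frees C14 as the primary alcohol.

Step 9
Reactants: 13 (2R,3S,7S)-2-(4-methoxybenzyloxy)-3,7-dimethyl-7-(triethylsilyloxy)non-8-en-1-ol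
Product: 14 (2R,3S,7S)-2-(4-methoxybenzyloxy)-3,7-dimethyl-7-(triethylsilyloxy)non-8-enal
Conditions: Dess–Martin periodinane, NaHCO3, CH2Cl2, 0 °C → rt; used at once
Reagents that add atoms: none
Why: Dess–Martin oxidation under bicarbonate buffer gives the α-alkoxy aldehyde without epimerising C13 or disturbing the PMB and silyl ethers.

Step 10
Reactants: 15 3-bromobut-3-en-1-ol
Product: 16 (3-bromobut-3-en-1-yloxy)(tert-butyl)dimethylsilane
Conditions: t-BuMe2SiCl, imidazole, CH2Cl2, rt
Reagents that add atoms: tert-butyldimethylsilyl chloride, CC(C)(C)[Si](C)(C)Cl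
Why: Standard silylation of a primary alcohol protects the hydroxyl of the alkenyl bromide before bromine–lithium exchange.

Step 11
Reactants: 14 (2R,3S,7S)-2-(4-methoxybenzyloxy)-3,7-dimethyl-7-(triethylsilyloxy)non-8-enal; 16 (3-bromobut-3-en-1-yloxy)(tert-butyl)dimethylsilane
Product: 19 (4R,5R,6S,10S)-1-(tert-butyldimethylsilyloxy)-5-(4-methoxybenzyloxy)-6,10-dimethyl-3-methylidene-10-(triethylsilyloxy)dodec-11-en-4-ol, via alkenyllithium 17 (not isolated), via alkenylmagnesium bromide 18 (not isolated)
Conditions: 16, t-BuLi (2 equiv), Et2O, −78 °C; MgBr2·OEt2; then 14 pre-complexed with MgBr2·OEt2, CH2Cl2, −78 °C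
Reagents that add atoms: none
Why: Chelation-controlled carbonyl addition (Cram chelate model), in which MgBr2 ties the aldehyde oxygen to the C13 OPMB oxygen in a five-membered chelate and alkenylmagnesium reagent 18 attacks the face away from the C12 chain, gives the 13,14-syn carbinol, that is (14R).

Step 12
Reactants: 19 bis-silylated allylic alcohol
Product: 20 (4R,5R,6S,10S)-5-(4-methoxybenzyloxy)-6,10-dimethyl-3-methylidenedodec-11-ene-1,4,10-triol
Conditions: Bu4NF, THF, rt → 40 °C
Reagents that add atoms: none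
Why: Fluoride-mediated desilylation removes the primary TBS ether and the tertiary TES ether, while the PMB ether, the allylic alcohol and both alkenes are inert to Bu4NF.

Step 13
Reactants: 20 triol
Product: 23 (5R)-5-[(1R,2S,6S)-6-hydroxy-1-(4-methoxybenzyloxy)-2,6-dimethyloct-7-en-1-yl]-4-methylideneoxolan-2-one, via hydroxy aldehyde 21 (not isolated), via lactol 22 (not isolated)
Conditions: TEMPO (2,2,6,6-tetramethylpiperidin-1-oxyl, cat.), PhI(OAc)2, CH2Cl2, rt
Reagents that add atoms: none
Why: Oxoammonium-mediated oxidative lactonisation of a 1,4-diol oxidises only the primary alcohol, the C14 hydroxyl traps aldehyde 21 as lactol 22 before the alkene can move into conjugation, and 22 is oxidised on to the γ-lactone, the tertiary alcohol being inert.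

Step 14
Reactants: 24 pent-1-en-4-yne
Product: 26 (1E)-1-iodo-2-methylpenta-1,4-diene, via alkenylalane 25 (not isolated)
Conditions: Me3Al, Cp2ZrCl2 (cat.), CH2Cl2, 0 °C → rt; I2, THF, −30 → 0 °C
Reagents that add atoms: trimethylaluminium, C[Al](C)C; iodine, II
Why: Zirconium-catalysed carboalumination of the terminal alkyne (Negishi carboalumination) adds methyl and aluminium syn with aluminium at the terminus, and iodinolysis of alkenylalane 25 with retention gives the E trisubstituted alkenyl iodide, the isolated terminal alkene reacting far more slowly.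

Step 15
Reactants: 23 vinyl β-methylene lactone; 26 (1E)-1-iodo-2-methylpenta-1,4-diene
Product: 27 (5R)-5-[(1R,2S,6S,7E,10E)-6-hydroxy-11-iodo-1-(4-methoxybenzyloxy)-2,6,10-trimethylundeca-7,10-dien-1-yl]-4-methylideneoxolan-2-one
Conditions: second-generation Hoveyda–Grubbs catalyst [RuCl2(H2IMes)(=CH-C6H4-2-OiPr), 10 mol %], 1,4-benzoquinone (10 mol %), 26 (3 equiv), CH2Cl2, 40 °C
Reagents that add atoms: none
Why: Olefin cross-metathesis joins the vinyl group of the free tertiary allylic alcohol to the terminal alkene of 26 with E geometry enforced by the quaternary C8, the 1,1-disubstituted lactone methylene and the trisubstituted iodoalkene being much poorer metathesis partners and benzoquinone suppressing migration of the skipped diene.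

Step 16
Reactants: 27 β-methylene lactone E-alkenyl iodide
Product: 29 (1S,3E,6E,8S,12S,13R,14R)-8-hydroxy-13-(4-methoxybenzyloxy)-4,8,12-trimethylcyclotetradeca-3,6-diene bearing the cis-fused γ-lactone C1–CH2–C(=O)–O–C14, via B-alkyl-9-BBN borane 28 (not isolated)
Conditions: 9-BBN (3 equiv), THF, 0 °C → rt; then slow addition to PdCl2(dppf) (20 mol %), AsPh3 (40 mol %), Cs2CO3 (4 equiv), DMF/THF/H2O, 2 mM, rt → 45 °C
Reagents that add atoms: none
Why: 9-BBN adds across the C1=C2 exocyclic methylene with boron on the terminal C2 and hydrogen on C1 (syn addition through a four-centre transition state), after which zerovalent palladium generated from PdCl2(dppf) inserts into the C3–I bond, the base-activated B-alkyl borane 28 transmetalates and reductive elimination forms C2–C3. The closest known reaction type is the hydroboration/B-alkyl Suzuki–Miyaura macrocyclisation of an alkene tethered to an alkenyl iodide. The 14-membered carbocycle is closed in the cross-coupling event by intramolecular sp3–sp2 bond formation under high dilution (slow addition of 28 to the catalyst), the γ-lactone being already in place. The new stereocentre C1 is set in the hydroboration, where the borane approaches the lactone face opposite the C14 side chain, so that hydrogen enters anti to it and C2 ends cis to C13, which is the cis ring fusion (1S). The step needs 9-BBN to choose the 1,1-disubstituted alkene over the E-C6=C7 alkene, the iodoalkene and the lactone carbonyl, which its strong preference for unhindered terminal alkenes and the shielding of C6=C7 by the quaternary C8 secure, while the free C8 hydroxyl at most consumes borane as a borinate that the aqueous base hydrolyses. The E geometry of C3=C4 from step 14 is kept because oxidative addition and reductive elimination proceed with retention at the alkenyl carbon.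

Step 17
Reactants: 29 macrocyclic lactone
Product: 30 15-(dimethylaminomethyl) derivative of 29 (aminomethyl group trans to C2)
Conditions: LiN(iPr)2 (2.3 equiv), THF, −78 °C; CH2=NMe2+ I−, −78 → 0 °C
Reagents that add atoms: dimethylmethyleneammonium iodide, C=[N+](C)C.[I-]
Why: Mannich reaction of the lithium lactone enolate (the C8 alkoxide being formed first by the extra base) with the iminium salt installs the aminomethyl group at C15 on the face away from C2, a configuration that the next step erases.

Step 18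
Reactants: 30 Mannich base
Product: 32 (1S,3E,6E,8S,12S,13R,14R)-8-hydroxy-13-(4-methoxybenzyloxy)-4,8,12-trimethylcyclotetradeca-3,6-diene bearing the cis-fused α-methylene-γ-lactone C1–C(=CH2)–C(=O)–O–C14, via trimethylammonium iodide 31 (not isolated)
Conditions: MeI, MeOH/CH2Cl2, rt; then aq. NaHCO3, CH2Cl2, rt
Reagents that add atoms: none
Why: Exhaustive N-methylation gives ammonium salt 31, which undergoes mild base-induced E1cB elimination of trimethylamine to the α-methylene lactone.

Step 19
Reactants: 32 α-methylene lactone PMB ether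
Product: 33 13-hydroxy compound (PMB removed from 32)
Conditions: DDQ, CH2Cl2/pH 7 phosphate buffer, 0 °C
Reagents that add atoms: none
Why: Oxidative PMB cleavage by DDQ in wet dichloromethane proceeds through the benzylic oxocarbenium ion and its hemiacetal and leaves the electron-poor methylene lactone, the alkenes and the tertiary alcohol untouched.

Step 20
Reactants: 33 13-hydroxy α-methylene lactone
Product: 34 13-acetate (1S,3E,6E,8S,12S,13R,14R)
Conditions: Ac2O (1.5 equiv), pyridine, 4-(dimethylamino)pyridine (cat.), CH2Cl2, 0 °C → rt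
Reagents that add atoms: acetic anhydride, CC(=O)OC(C)=O
Why: Nucleophile-catalysed acetylation acylates the secondary C13 hydroxyl selectively because the tertiary C8 alcohol next to a quaternary centre is much less reactive.

Step 21
Reactants: 34 13-acetate diene
Product: 35 target, (1S,3R,4R,6E,8S,12S,13R,14R)-13-acetoxy-3,4-epoxy-8-hydroxy α-methylene lactone
Conditions: D-fructose-derived ketone catalyst (1,2:4,5-di-O-isopropylidene-β-D-erythro-2,3-hexodiulo-2,6-pyranose, 0.3 equiv), KHSO5 (as 2KHSO5·KHSO4·K2SO4), K2CO3, Bu4NHSO4, Na2B4O7 buffer, MeCN/CH2(OMe)2/H2O, 0 °C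
Reagents that add atoms: potassium peroxymonosulfate, [K+].[O-]S(=O)(=O)OO
Why: Shi asymmetric epoxidation, in which the chiral dioxirane from the D-fructose-derived ketone attacks the most electron-rich, trisubstituted E-C3=C4 alkene through a spiro transition state on the face that gives the (3R,4R)-oxirane with retention of alkene geometry, is reagent-controlled, while the disubstituted C6=C7 alkene next to the quaternary C8 reacts more slowly and the electron-poor methylene lactone is not attacked.

**Compound list**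

1 | (S)-linalool | CC(C)=CCC[C@](C)(O)C=C | starting material
2 | triethyl{[(3S)-3,7-dimethylocta-1,6-dien-3-yl]oxy}silane | CC(C)=CCC[C@](C)(O[Si](CC)(CC)CC)C=C | intermediate
3 | (4S)-4-methyl-4-(triethylsilyloxy)hex-5-enal | O=CCC[C@](C)(O[Si](CC)(CC)CC)C=C | intermediate (not isolated)
4 | (4S)-4-methyl-4-(triethylsilyloxy)hex-5-en-1-ol | OCCC[C@](C)(O[Si](CC)(CC)CC)C=C | intermediate
5 | (3S)-6-iodo-3-methyl-3-(triethylsilyloxy)hex-1-ene | ICCC[C@](C)(O[Si](CC)(CC)CC)C=C | intermediate
6 | (E)-but-2-en-1-ol | C/C=C/CO | starting material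
7 | [(2S,3S)-3-methyloxiran-2-yl]methanol | C[C@@H]1O[C@H]1CO | intermediate
8 | (2S,3S)-2-[(4-methoxybenzyloxy)methyl]-3-methyloxirane | C[C@@H]1O[C@H]1COCc1ccc(OC)cc1 | intermediate
9 | [(4S)-4-methyl-4-(triethylsilyloxy)hex-5-en-1-yl]lithium | [Li]CCC[C@](C)(O[Si](CC)(CC)CC)C=C | intermediate (not isolated)
10 | [(4S)-4-methyl-4-(triethylsilyloxy)hex-5-en-1-yl]magnesium bromide | Br[Mg]CCC[C@](C)(O[Si](CC)(CC)CC)C=C | intermediate (not isolated)
11 | (2R,3S,7S)-1-(4-methoxybenzyloxy)-3,7-dimethyl-7-(triethylsilyloxy)non-8-en-2-ol | COc1ccc(COC[C@H](O)[C@@H](C)CCC[C@](C)(O[Si](CC)(CC)CC)C=C)cc1 | intermediate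
12 | (4R)-2-(4-methoxyphenyl)-4-[(2S,6S)-6-methyl-6-(triethylsilyloxy)oct-7-en-2-yl]-1,3-dioxolane, acetal carbon unassigned | COc1ccc(C2OC[C@@H]([C@@H](C)CCC[C@](C)(O[Si](CC)(CC)CC)C=C)O2)cc1 | intermediate
13 | (2R,3S,7S)-2-(4-methoxybenzyloxy)-3,7-dimethyl-7-(triethylsilyloxy)non-8-en-1-ol | OC[C@H](OCc1ccc(OC)cc1)[C@@H](C)CCC[C@](C)(O[Si](CC)(CC)CC)C=C | intermediate
14 | (2R,3S,7S)-2-(4-methoxybenzyloxy)-3,7-dimethyl-7-(triethylsilyloxy)non-8-enal | O=C[C@H](OCc1ccc(OC)cc1)[C@@H](C)CCC[C@](C)(O[Si](CC)(CC)CC)C=C | intermediate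
15 | 3-bromobut-3-en-1-ol | C=C(Br)CCO | starting material
16 | (3-bromobut-3-en-1-yloxy)(tert-butyl)dimethylsilane | C=C(Br)CCO[Si](C)(C)C(C)(C)C | intermediate
17 | [4-(tert-butyldimethylsilyloxy)but-1-en-2-yl]lithium | C=C([Li])CCO[Si](C)(C)C(C)(C)C | intermediate (not isolated)
18 | [4-(tert-butyldimethylsilyloxy)but-1-en-2-yl]magnesium bromide | C=C([Mg]Br)CCO[Si](C)(C)C(C)(C)C | intermediate (not isolated)
19 | (4R,5R,6S,10S)-1-(tert-butyldimethylsilyloxy)-5-(4-methoxybenzyloxy)-6,10-dimethyl-3-methylidene-10-(triethylsilyloxy)dodec-11-en-4-ol | C=C(CCO[Si](C)(C)C(C)(C)C)[C@@H](O)[C@H](OCc1ccc(OC)cc1)[C@@H](C)CCC[C@](C)(O[Si](CC)(CC)CC)C=C | intermediate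
20 | (4R,5R,6S,10S)-5-(4-methoxybenzyloxy)-6,10-dimethyl-3-methylidenedodec-11-ene-1,4,10-triol | C=C(CCO)[C@@H](O)[C@H](OCc1ccc(OC)cc1)[C@@H](C)CCC[C@](C)(O)C=C | intermediate
21 | (4R,5R,6S,10S)-4,10-dihydroxy-5-(4-methoxybenzyloxy)-6,10-dimethyl-3-methylidenedodec-11-enal | C=C(CC=O)[C@@H](O)[C@H](OCc1ccc(OC)cc1)[C@@H](C)CCC[C@](C)(O)C=C | intermediate (not isolated)
22 | (5R)-5-[(1R,2S,6S)-6-hydroxy-1-(4-methoxybenzyloxy)-2,6-dimethyloct-7-en-1-yl]-4-methylideneoxolan-2-ol, anomer mixture | C=C1CC(O)O[C@H]1[C@H](OCc1ccc(OC)cc1)[C@@H](C)CCC[C@](C)(O)C=C | intermediate (not isolated)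
23 | (5R)-5-[(1R,2S,6S)-6-hydroxy-1-(4-methoxybenzyloxy)-2,6-dimethyloct-7-en-1-yl]-4-methylideneoxolan-2-one | C=C1CC(=O)O[C@H]1[C@H](OCc1ccc(OC)cc1)[C@@H](C)CCC[C@](C)(O)C=C | intermediate
24 | pent-1-en-4-yne | C=CCC#C | starting material
25 | dimethyl[(1E)-2-methylpenta-1,4-dien-1-yl]alane | C=CC/C(C)=C/[Al](C)C | intermediate (not isolated)
26 | (1E)-1-iodo-2-methylpenta-1,4-diene | C=CC/C(C)=C/I | intermediate
27 | (5R)-5-[(1R,2S,6S,7E,10E)-6-hydroxy-11-iodo-1-(4-methoxybenzyloxy)-2,6,10-trimethylundeca-7,10-dien-1-yl]-4-methylideneoxolan-2-one | C=C1CC(=O)O[C@H]1[C@H](OCc1ccc(OC)cc1)[C@@H](C)CCC[C@](C)(O)/C=C/C/C(C)=C/I | intermediate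
28 | (4S,5R)-4-[(9-borabicyclo[3.3.1]nonan-9-yl)methyl]-5-[(1R,2S,6S,7E,10E)-6-hydroxy-11-iodo-1-(4-methoxybenzyloxy)-2,6,10-trimethylundeca-7,10-dien-1-yl]oxolan-2-one | C(B1C2CCCC1CCC2)[C@H]1CC(=O)O[C@H]1[C@H](OCc1ccc(OC)cc1)[C@@H](C)CCC[C@](C)(O)/C=C/C/C(C)=C/I | intermediate (not isolated)
29 | (1S,3E,6E,8S,12S,13R,14R)-8-hydroxy-13-(4-methoxybenzyloxy)-4,8,12-trimethylcyclotetradeca-3,6-diene with cis-fused γ-lactone C1–CH2–C(=O)–O–C14 | C1C(=O)O[C@H]2[C@H](OCc3ccc(OC)cc3)[C@@H](C)CCC[C@](C)(O)/C=C/C/C(C)=C/C[C@@H]12 | intermediate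
30 | 15-(dimethylaminomethyl) derivative of 29, aminomethyl trans to C2 | CN(C)C[C@@H]1C(=O)O[C@H]2[C@H](OCc3ccc(OC)cc3)[C@@H](C)CCC[C@](C)(O)/C=C/C/C(C)=C/C[C@@H]12 | intermediate
31 | 15-(trimethylammoniomethyl) iodide of 29 | C[N+](C)(C)C[C@@H]1C(=O)O[C@H]2[C@H](OCc3ccc(OC)cc3)[C@@H](C)CCC[C@](C)(O)/C=C/C/C(C)=C/C[C@@H]12.[I-] | intermediate (not isolated)
32 | α-methylene lactone, 13-OPMB, 8-OH, (1S,3E,6E,8S,12S,13R,14R) | C=C1C(=O)O[C@H]2[C@H](OCc3ccc(OC)cc3)[C@@H](C)CCC[C@](C)(O)/C=C/C/C(C)=C/C[C@@H]12 | intermediate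
33 | α-methylene lactone, 13-OH, 8-OH | C=C1C(=O)O[C@H]2[C@H](O)[C@@H](C)CCC[C@](C)(O)/C=C/C/C(C)=C/C[C@@H]12 | intermediate
34 | α-methylene lactone, 13-OAc, 8-OH | C=C1C(=O)O[C@H]2[C@H](OC(C)=O)[C@@H](C)CCC[C@](C)(O)/C=C/C/C(C)=C/C[C@@H]12 | intermediate
35 | CNP0202356.4, (1S,3R,4R,6E,8S,12S,13R,14R) | C=C1C(=O)O[C@H]2[C@H](OC(C)=O)[C@@H](C)CCC[C@](C)(O)/C=C/C[C@@]3(C)O[C@@H]3C[C@@H]12 | target

**Step count and risks**

Total step count: 21. Longest linear sequence: 17 steps from (S)-linalool (steps 1–3, 6–9, 11–13, 15–21).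

Steps most likely to fail:

Step 16 (key step). The ring closure may lose out to intermolecular coupling, or transmetalation of the hindered B-alkyl borane may be slow enough for protodeboronation and β-hydride elimination to compete; face selectivity at C1 could also be lower than expected. The fallback sets out from 27 and returns at 29. Compound 27 is hydroborated with 9-BBN as before and borane 28 is oxidised with buffered NaBO3·4H2O to the primary alcohol F1. F1 is converted at once into the primary iodide F2 (I2, PPh3, imidazole). LiCl-activated zinc dust inserts selectively into the alkyl C–I bond to give the alkylzinc iodide F3 (not isolated), which tolerates the hindered tertiary alcohol for the duration of the coupling. Intramolecular Negishi coupling with Pd(PPh3)4 under high dilution then gives 29. This separates the C1-setting hydroboration from the ring closure, allows the C1 configuration to be checked and purified at F1, and replaces boron-to-palladium transfer by the faster zinc-to-palladium transfer in a base-free medium.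

Step 11. Incomplete chelation would erode facial selectivity at C14. The fallback sets out from 14 and returns at 19. Alkenyllithium 17 is added to 14 in THF without magnesium salt (Felkin–Anh mode), which should favour the (14S) carbinol F4. C14 is then inverted by Mitsunobu esterification with 4-nitrobenzoic acid (PPh3, diisopropyl azodicarboxylate) to the (14R) 4-nitrobenzoate F5. Methanolysis (K2CO3, MeOH) gives 19. Any (14S) material from the main route can be fed into the same inversion.

Step 15. Metathesis at the hindered vinyl group may be sluggish, so that homodimerisation or double-bond migration of 26 and reaction at the lactone methylene take over. The fallback sets out from 13 and returns at 27; it runs the metathesis before the second terminal alkene exists. Compound 13 is desilylated (Bu4NF) to the diol F6, which is cross-metathesised with 26 under the conditions of step 15 to the E-alkenyl iodide F7. Dess–Martin oxidation gives the aldehyde F8. Chelation-controlled addition of excess 18 (MgBr2·OEt2, −78 °C) gives the carbinol F9, and Bu4NF gives the triol F10. Oxidative lactonisation (TEMPO, PhI(OAc)2) through the hydroxy aldehyde F11 and the lactol F12 gives 27.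

**Further compounds**

F1 | step 16 | (4R,5R)-4-(hydroxymethyl)-5-[(1R,2S,6S,7E,10E)-6-hydroxy-11-iodo-1-(4-methoxybenzyloxy)-2,6,10-trimethylundeca-7,10-dien-1-yl]oxolan-2-one | OC[C@H]1CC(=O)O[C@H]1[C@H](OCc1ccc(OC)cc1)[C@@H](C)CCC[C@](C)(O)/C=C/C/C(C)=C/I
F2 | step 16 | C2 primary iodide corresponding to F1 | IC[C@H]1CC(=O)O[C@H]1[C@H](OCc1ccc(OC)cc1)[C@@H](C)CCC[C@](C)(O)/C=C/C/C(C)=C/I
F3 | step 16 | C2 alkylzinc iodide corresponding to F2 | I[Zn]C[C@H]1CC(=O)O[C@H]1[C@H](OCc1ccc(OC)cc1)[C@@H](C)CCC[C@](C)(O)/C=C/C/C(C)=C/I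
F4 | step 11 | (14S) epimer of 19 | C=C(CCO[Si](C)(C)C(C)(C)C)[C@H](O)[C@H](OCc1ccc(OC)cc1)[C@@H](C)CCC[C@](C)(O[Si](CC)(CC)CC)C=C
F5 | step 11 | (14R) 4-nitrobenzoate of 19 | C=C(CCO[Si](C)(C)C(C)(C)C)[C@@H](OC(=O)c1ccc(cc1)[N+](=O)[O-])[C@H](OCc1ccc(OC)cc1)[C@@H](C)CCC[C@](C)(O[Si](CC)(CC)CC)C=C
F6 | step 15 | (2R,3S,7S)-2-(4-methoxybenzyloxy)-3,7-dimethylnon-8-ene-1,7-diol | OC[C@H](OCc1ccc(OC)cc1)[C@@H](C)CCC[C@](C)(O)C=C
F7 | step 15 | (2R,3S,7S,8E,11E)-12-iodo-2-(4-methoxybenzyloxy)-3,7,11-trimethyldodeca-8,11-diene-1,7-diol | OC[C@H](OCc1ccc(OC)cc1)[C@@H](C)CCC[C@](C)(O)/C=C/C/C(C)=C/I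
F8 | step 15 | (2R,3S,7S,8E,11E)-7-hydroxy-12-iodo-2-(4-methoxybenzyloxy)-3,7,11-trimethyldodeca-8,11-dienal | O=C[C@H](OCc1ccc(OC)cc1)[C@@H](C)CCC[C@](C)(O)/C=C/C/C(C)=C/I
F9 | step 15 | C16 TBS ether of F10 | C=C(CCO[Si](C)(C)C(C)(C)C)[C@@H](O)[C@H](OCc1ccc(OC)cc1)[C@@H](C)CCC[C@](C)(O)/C=C/C/C(C)=C/I
F10 | step 15 | triol corresponding to 20 with the E-alkenyl iodide side chain | C=C(CCO)[C@@H](O)[C@H](OCc1ccc(OC)cc1)[C@@H](C)CCC[C@](C)(O)/C=C/C/C(C)=C/I
F11 | step 15 | hydroxy aldehyde corresponding to 21 with the E-alkenyl iodide side chain | C=C(CC=O)[C@@H](O)[C@H](OCc1ccc(OC)cc1)[C@@H](C)CCC[C@](C)(O)/C=C/C/C(C)=C/I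
F12 | step 15 | lactol corresponding to 22 with the E-alkenyl iodide side chain | C=C1CC(O)O[C@H]1[C@H](OCc1ccc(OC)cc1)[C@@H](C)CCC[C@](C)(O)/C=C/C/C(C)=C/I
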